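**Plan**

- Numbering: carbocycle C1–C10; C1–C10 epoxide (C10 bears C14H2OH); cis C2=C3; C4–C5 epoxide (C4 bears C15H3); lactone oxygen on C6; butenolide ring O–C6–C7=C11–C12(=O) with C13H2OAc on C11; methacrylate on C8.
- Enabling feature: the C4–C5 epoxide oxygen and the C6 lactone oxygen of the butenolide ring sit on neighbouring carbons, which is what a C4 carbinol and the C12 carboxyl leave when they add in turn across a cis C5=C6 alkene.
- Cuts (retro): C8 and C13 esters and the C14 silyl ether; the C4–O–C5 epoxide (to C4–OH and C5–I); C6–O and C5–I together (iodolactonization of a ten-membered (2E,4Z)-dienoic acid); ring bond C6–C7 (Stille); C7–C11 (aldol); C1–C2 (Sonogashira).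
- Forward: a west fragment (C2–C6, C15) and an east fragment (C7–C10, C14, C1) are joined at C1–C2, C11–C13 are added at C7, the ten-membered ring closes at C6–C7, then the butenolide ring (key step) and last the C4–C5 epoxide; the two acyl groups go on at the end.
- Stereochemistry: C4 from a Sharpless epoxidation of (E)-3-methylpent-2-en-4-yn-1-ol; C8 from methyl (S)-glycidate; C10 and C1 from a second Sharpless epoxidation; C5 and C6 relayed from C4 in the key step; the cis ring alkenes from syn reductions; the C7=C11 geometry from a chelated enolate.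

Key step: step 22

Remark: the enynol, methyl (S)-glycidate and methyl 3-hydroxypropanoate are taken as purchasable, and every basic step is quenched with aqueous NH4Cl or pH 5 buffer, so lithium and sodium leave as chlorides.

**Route**

Step 1
Reactants: 1 (2E)-3-methylpent-2-en-4-yn-1-ol
Product: 2 [(2S,3S)-3-ethynyl-3-methyloxiran-2-yl]methanol
Conditions: Ti(OiPr)4 (10 mol%), L-(+)-diisopropyl tartrate (12 mol%), t-BuOOH, 4 Å molecular sieves, CH2Cl2, −20 °C
Reagents that add atoms: tert-butyl hydroperoxide, CC(C)(C)OO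
Why: Sharpless asymmetric epoxidation of a 3,3-disubstituted (E)-allylic alcohol, in which the titanium tartrate complex delivers oxygen to one alkene face (same sense as for geraniol) and so sets the quaternary carbon that becomes C4, the alkyne being inert.

Step 2
Reactants: 2 [(2S,3S)-3-ethynyl-3-methyloxiran-2-yl]methanol
Product: 3 [(2S,3S)-3-methyl-3-[(tributylstannyl)ethynyl]oxiran-2-yl]methanol
Conditions: n-BuLi (2.05 equiv), THF, −78 °C; Bu3SnCl, −78 → 0 °C; used crude
Reagents that add atoms: tributyltin chloride, CCCC[Sn](Cl)(CCCC)CCCC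
Why: Double deprotonation (hydroxyl and terminal alkyne) followed by C-stannylation of the acetylide (alkynyllithium substitution at tin), with any O–Sn bond hydrolysed on work-up and the epoxide untouched at low temperature.

Step 3
Reactants: 3 [(2S,3S)-3-methyl-3-[(tributylstannyl)ethynyl]oxiran-2-yl]methanol
Product: 4 [(2S,3S)-3-methyl-3-[(Z)-2-(tributylstannyl)ethenyl]oxiran-2-yl]methanol
Conditions: Cp2Zr(H)Cl (2.2 equiv), THF, rt; then H2O
Reagents that add atoms: none
Why: Hydrozirconation of the stannylalkyne (syn addition of Zr–H with zirconium on the tin-bearing carbon) and protonolysis with retention give the (Z)-alkenylstannane, one equivalent of the hydride being spent on the hydroxyl group.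

Step 4
Reactants: 4 [(2S,3S)-3-methyl-3-[(Z)-2-(tributylstannyl)ethenyl]oxiran-2-yl]methanol
Product: 5 (2R,3S)-2-(chloromethyl)-3-methyl-3-[(Z)-2-(tributylstannyl)ethenyl]oxirane
Conditions: PPh3, CCl4, NaHCO3, 70 °C
Reagents that add atoms: tetrachloromethane, ClC(Cl)(Cl)Cl
Why: Appel chlorination of the primary alcohol under neutral conditions (SN2 at CH2, no stereocentre touched; the descriptor at C2 changes only through priorities).

Step 5
Reactants: 5 (2R,3S)-2-(chloromethyl)-3-methyl-3-[(Z)-2-(tributylstannyl)ethenyl]oxirane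
Product: 6 (1Z,3S)-3-methyl-1-(tributylstannyl)pent-1-en-4-yn-3-ol (west fragment: C6=C5, C4 with C15, C3≡C2)
Conditions: LiN(iPr)2 (3.3 equiv), THF, −78 → −20 °C
Reagents that add atoms: none
Why: Base-induced double elimination of a 2,3-epoxy chloride (epoxide opening to the chloroallylic alkoxide, then dehydrochlorination) gives the tertiary propargylic alcohol without breaking the C–O bond at the quaternary carbon, so the epoxide configuration becomes the C4 carbinol configuration, and the amide base does not exchange with the alkenylstannane.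

Step 6
Reactants: 7 methyl (2S)-oxirane-2-carboxylate
Product: 8 methyl (2S)-2-hydroxypent-4-ynoate
Conditions: HC≡CH, n-BuLi, THF, −78 °C; BF3·OEt2; then 7, −78 °C
Reagents that add atoms: acetylene, C#C
Why: BF3-mediated opening of a terminal epoxide by an alkynyllithium at the unsubstituted carbon (Yamaguchi–Hirao alkynylation), the ester being inert to the alkynylborate at −78 °C and the C–O bond at the stereocentre (future C8) being retained.

Step 7
Reactants: 8 methyl (2S)-2-hydroxypent-4-ynoate
Product: 9 methyl (2S)-2-[(triethylsilyl)oxy]pent-4-ynoate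
Conditions: Et3SiCl, imidazole, CH2Cl2, 0 °C
Reagents that add atoms: chlorotriethylsilane, CC[Si](Cl)(CC)CC
Why: Standard silyl ether formation at the secondary hydroxyl (imidazole-promoted silylation).

Step 8
Reactants: 9 methyl (2S)-2-[(triethylsilyl)oxy]pent-4-ynoate
Product: 10 methyl (2S,4Z)-5-[dimethyl(phenyl)silyl]-4-formyl-2-[(triethylsilyl)oxy]pent-4-enoate
Conditions: PhMe2SiH, CO (20 bar), Rh4(CO)12 (0.5 mol%), Et3N (cat.), toluene, 90 °C
Reagents that add atoms: dimethylphenylsilane, C[SiH](C)c1ccccc1; carbon monoxide, [C-]#[O+]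
Why: Rhodium-catalysed silylformylation of a terminal alkyne adds formyl (future C14) to the internal carbon (future C10) and silicon to the terminal carbon (future C1) in a syn fashion, which fixes C14 cis to the later C1 substituent.

Step 9
Reactants: 10 methyl (2S,4Z)-5-[dimethyl(phenyl)silyl]-4-formyl-2-[(triethylsilyl)oxy]pent-4-enoate
Product: 11 methyl (2S,4Z)-5-[dimethyl(phenyl)silyl]-4-(hydroxymethyl)-2-[(triethylsilyl)oxy]pent-4-enoate
Conditions: NaBH4, THF/MeOH, −20 °C
Reagents that add atoms: none
Why: 1,2-Reduction of the enal by borohydride, which at low temperature is much faster than attack on the α-silyloxy ester.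

Step 10
Reactants: 11 methyl (2S,4Z)-5-[dimethyl(phenyl)silyl]-4-(hydroxymethyl)-2-[(triethylsilyl)oxy]pent-4-enoate
Product: 12 methyl (2S,4Z)-4-(hydroxymethyl)-5-iodo-2-[(triethylsilyl)oxy]pent-4-enoate (east fragment: C7 ester, C8, C9, C10 with C14, C1 iodide)
Conditions: N-iodosuccinimide, 2,6-lutidine, (CF3)2CHOH, 0 °C
Reagents that add atoms: N-iodosuccinimide, O=C1CCC(=O)N1I
Why: Iododesilylation of the alkenylsilane (electrophilic ipso substitution through the β-silyl cation) proceeds with retention and leaves iodine cis to the hydroxymethyl group.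

Step 11
Reactants: 12 methyl (2S,4Z)-4-(hydroxymethyl)-5-iodo-2-[(triethylsilyl)oxy]pent-4-enoate; 6 (1Z,3S)-3-methyl-1-(tributylstannyl)pent-1-en-4-yn-3-ol
Product: 13 methyl (2S,4Z,8S,9Z)-8-hydroxy-4-(hydroxymethyl)-8-methyl-10-(tributylstannyl)-2-[(triethylsilyl)oxy]deca-4,9-dien-6-ynoate
Conditions: Pd(PPh3)2Cl2 (3 mol%), CuI (6 mol%), Et3N, THF, rt
Reagents that add atoms: none
Why: Sonogashira coupling forms C1–C2 with retention at the C1=C10 alkene at room temperature, where the alkenylstannane does not transmetallate, and creates no stereocentre.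

Step 12
Reactants: 13 the enyne diol
Product: 14 methyl (2S)-3-[(2S,3R)-2-(hydroxymethyl)-3-[(3S,4Z)-3-hydroxy-3-methyl-5-(tributylstannyl)pent-4-en-1-yn-1-yl]oxiran-2-yl]-2-[(triethylsilyl)oxy]propanoate (C1–C10 epoxide)
Conditions: Ti(OiPr)4 (1.1 equiv), L-(+)-diisopropyl tartrate (1.3 equiv), t-BuOOH, 4 Å molecular sieves, CH2Cl2, −25 °C
Reagents that add atoms: tert-butyl hydroperoxide, CC(C)(C)OO
Why: Sharpless asymmetric epoxidation directed by the C14 hydroxyl sets C10 and C1 by reagent control, syn oxygen transfer keeping C9 and C2 trans on the epoxide, while the tertiary C4 alcohol is a poor substrate for the titanium reagent and the alkenylstannane is not oxidised.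

Step 13
Reactants: 14 the epoxy diol
Product: 15 the C14 tert-butyldimethylsilyl ether of 14
Conditions: t-BuMe2SiCl, imidazole, CH2Cl2, 0 °C
Reagents that add atoms: tert-butylchlorodimethylsilane, CC(C)(C)[Si](C)(C)Cl
Why: Silylation of the primary hydroxyl only, since the tertiary C4 hydroxyl does not react with this chlorosilane and imidazole.

Step 14
Reactants: 15 the C14 silyl ether
Product: 16 the C7 aldehyde (methyl ester of 15 reduced to CHO)
Conditions: i-Bu2AlH (2.2 equiv), CH2Cl2, −78 °C
Reagents that add atoms: none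
Why: Low-temperature aluminium hydride reduction of an α-silyloxy methyl ester stops at the aldehyde through the stable tetrahedral aluminate, one further equivalent being consumed by the C4 hydroxyl.

Step 15
Reactants: 17 methyl 3-hydroxypropanoate
Product: 18 methyl 3-[(triethylsilyl)oxy]propanoate
Conditions: Et3SiCl, imidazole, CH2Cl2, 0 °C
Reagents that add atoms: chlorotriethylsilane, CC[Si](Cl)(CC)CC
Why: Standard silyl ether formation at the primary hydroxyl (imidazole-promoted silylation).

Step 16
Reactants: 16 the C7 aldehyde; 18 methyl 3-[(triethylsilyl)oxy]propanoate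
Product: 19 the aldol adduct (C7 carbinol; C11 bearing CO2Me and CH2OSiEt3; mixture at C7 and C11)
Conditions: 18, LiN(iPr)2, THF, −78 °C; then 16, −78 °C
Reagents that add atoms: none
Why: Aldol addition of the lithium ester enolate, kept at −78 °C so that it does not lose silanolate, forms C7–C11, and the two new centres may form as a mixture because both become sp2 in the next two steps.

Step 17
Reactants: 19 the aldol adduct
Product: 20 the β-keto ester (C7 ketone; mixture at C11)
Conditions: Dess–Martin periodinane, NaHCO3, CH2Cl2, 0 °C → rt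
Reagents that add atoms: none
Why: Dess–Martin oxidation of the secondary alcohol under buffered, non-basic conditions that neither epimerise C8 nor eliminate the C13 silyloxy group.

Step 18
Reactants: 20 the β-keto ester
Product: 21 the (Z)-enol triflate, C7(OTf)=C11(CH2OSiEt3)CO2Me with OTf cis to CO2Me
Conditions: NaH (1.05 equiv), THF, 0 °C; N-(5-chloropyridin-2-yl)bis(trifluoromethanesulfonyl)imide, 0 °C → rt
Reagents that add atoms: N-(5-chloropyridin-2-yl)bis(trifluoromethanesulfonyl)imide, O=S(=O)(N(c1ccc(Cl)cn1)S(=O)(=O)C(F)(F)F)C(F)(F)F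
Why: O-Sulfonylation of the sodium enolate of the β-keto ester, in which chelation of sodium between the two carbonyl oxygens holds the C7 oxygen cis to the ester and so gives the (Z)-enol triflate with C13 cis to C8, one equivalent of NaH removing only the C11 proton.

Step 19
Reactants: 21 the (Z)-enol triflate
Product: 22 the cis C2=C3 alkene (cyclisation precursor)
Conditions: H2 (1 atm), Pd/CaCO3 poisoned with Pb(OAc)2, quinoline, EtOAc, rt
Reagents that add atoms: none
Why: Lindlar semi-hydrogenation adds hydrogen syn to the only alkyne to give the cis C2=C3 alkene, quinoline keeping the alkenylstannane and the tetrasubstituted enol triflate from reacting.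

Step 20
Reactants: 22 the cis C2=C3 alkene
Product: 23 the ten-membered (2E,4Z)-dienoate methyl ester (ring closed at C6–C7; CO2Me cis to C6)
Conditions: Pd2(dba)3 (10 mol%), AsPh3 (40 mol%), NMP, 40 °C, 1 mM, slow addition
Reagents that add atoms: none
Why: Intramolecular Stille coupling of the (Z)-alkenylstannane with the activated β-triflyloxy enoate forms C6–C7 with retention at both alkenes, the two cis alkenes flanking C4 bringing the chain ends together and the arsine-ligated zerovalent palladium inserting into C–OTf faster than it ionises the vinyl epoxide.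

Step 21
Reactants: 23 the macrocyclic methyl ester
Product: 24 the macrocyclic (2E,4Z)-dienoic acid (C4 OH free; C8 and C13 OSiEt3; C14 OSiMe2tBu)
Conditions: LiOH, THF/MeOH/H2O, 40 °C; then pH 5
Reagents that add atoms: lithium hydroxide, [Li+].[OH-]
Why: Saponification of the methyl ester by acyl–oxygen cleavage, to which the silyl ethers, the epoxide and the tertiary alcohol are stable.

Step 22
Reactants: 24 the macrocyclic (2E,4Z)-dienoic acid
Product: 25 the iodolactone (butenolide O–C6–C7=C11–C12(=O); iodine on C5 anti to the lactone oxygen; C4 OH free)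
Conditions: I2 (3 equiv), NaHCO3, MeCN/H2O, 0 °C, dark
Reagents that add atoms: iodine, II
Why: Iodine adds reversibly to the cis C5=C6 alkene and the C12 carboxylate, held cis to C6 across C7=C11, opens the iodonium ion at C6 from the side opposite to iodine, forming the C6–O and C5–I bonds. The closest known reaction is the iodolactonization of (2Z,4Z)-2,4-dienoic acids to 5-(1-iodoalkyl)butenolides. The butenolide ring closes 5-exo-trig, 6-endo attack at C5 being disfavoured because C6 is the allylic end of the iodonium ion and C5 is neopentyl-like next to the fully substituted C4. C5 is set by the face that iodine takes, which the C4 carbinol fixes: its small hydroxyl is the only C4 substituent that can eclipse the cis alkene next to C7, so methyl and the ring carbon C3 flank the two faces and iodine should add anti to methyl, and C6 then follows from the anti opening. The step needs C5=C6 to react in preference to C2=C3 and lactonisation to outrun a semipinacol shift from C4; only C5=C6 has the carboxylate within reach, iodonium formation elsewhere is reversible, and bicarbonate at 0 °C keeps the medium neutral for the vinyl epoxide. In the product the C4 oxygen can turn anti to the C5–I bond with C3 and C6 gauche, which is the arrangement the next step needs for the cis epoxide.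

Step 23
Reactants: 25 the iodolactone
Product: 26 the bis-epoxy butenolide (cis C4–C5 epoxide; C8 and C13 OSiEt3; C14 OSiMe2tBu)
Conditions: Ag2O, THF/H2O, rt, dark
Reagents that add atoms: none
Why: Halohydrin-to-epoxide closure (intramolecular Williamson reaction) in which Ag2O takes up iodide while the C4 oxygen attacks C5 from the rear, so that C5 is inverted and the cis C4–C5 epoxide results.

Step 24
Reactants: 26 the bis-epoxy butenolide
Product: 27 the C8,C13-diol (C14 OSiMe2tBu retained)
Conditions: HF·pyridine, pyridine, THF, 0 °C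
Reagents that add atoms: none
Why: Fluoride cleavage of the two triethylsilyl ethers under pyridine-buffered conditions that leave the hindered primary tert-butyldimethylsilyl ether and both epoxides intact.

Step 25
Reactants: 27 the C8,C13-diol
Product: 28 the C13 acetate (C8 OH free)
Conditions: AcCl (1.1 equiv), 2,4,6-collidine, CH2Cl2, −78 °C
Reagents that add atoms: acetyl chloride, CC(=O)Cl
Why: Chemoselective acetylation of the primary allylic hydroxyl over the hindered secondary C8 hydroxyl with acetyl chloride and collidine at low temperature.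

Step 26
Reactants: 28 the C13 acetate
Product: 29 the C8 methacrylate (C14 OSiMe2tBu)
Conditions: methacrylic anhydride, Et3N, DMAP (cat.), CH2Cl2, 0 °C → rt
Reagents that add atoms: methacrylic anhydride, C=C(C)C(=O)OC(=O)C(C)=C
Why: DMAP-catalysed acylation of the secondary C8 hydroxyl by the anhydride (nucleophilic catalysis) with retention at C8 under conditions too mild to deprotonate the butenolide at C6.

Step 27
Reactants: 29 the C8 methacrylate
Product: 30 the target
Conditions: Bu4NF, AcOH, THF, 0 °C → rt
Reagents that add atoms: none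
Why: Fluoride cleavage of the C14 silyl ether, buffered with acetic acid so that the butenolide, the two esters and the epoxides are not exposed to basic fluoride.

**Compound list**

1 | (2E)-3-methylpent-2-en-4-yn-1-ol | C#C/C(C)=C/CO | starting material
2 | [(2S,3S)-3-ethynyl-3-methyloxiran-2-yl]methanol | C#C[C@]1(C)O[C@H]1CO | intermediate
3 | [(2S,3S)-3-methyl-3-[(tributylstannyl)ethynyl]oxiran-2-yl]methanol | CCCC[Sn](CCCC)(CCCC)C#C[C@]1(C)O[C@H]1CO | intermediate
4 | [(2S,3S)-3-methyl-3-[(Z)-2-(tributylstannyl)ethenyl]oxiran-2-yl]methanol | CCCC[Sn](CCCC)(CCCC)/C=C\[C@]1(C)O[C@H]1CO | intermediate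
5 | (2R,3S)-2-(chloromethyl)-3-methyl-3-[(Z)-2-(tributylstannyl)ethenyl]oxirane | CCCC[Sn](CCCC)(CCCC)/C=C\[C@]1(C)O[C@H]1CCl | intermediate
6 | (1Z,3S)-3-methyl-1-(tributylstannyl)pent-1-en-4-yn-3-ol | C#C[C@@](C)(O)/C=C\[Sn](CCCC)(CCCC)CCCC | intermediate
7 | methyl (2S)-oxirane-2-carboxylate (methyl (S)-glycidate) | COC(=O)[C@@H]1CO1 | starting material
8 | methyl (2S)-2-hydroxypent-4-ynoate | COC(=O)[C@@H](O)CC#C | intermediate
9 | methyl (2S)-2-[(triethylsilyl)oxy]pent-4-ynoate | COC(=O)[C@@H](O[Si](CC)(CC)CC)CC#C | intermediate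
10 | methyl (2S,4Z)-5-[dimethyl(phenyl)silyl]-4-formyl-2-[(triethylsilyl)oxy]pent-4-enoate | COC(=O)[C@@H](O[Si](CC)(CC)CC)C/C(C=O)=C/[Si](C)(C)c1ccccc1 | intermediate
11 | methyl (2S,4Z)-5-[dimethyl(phenyl)silyl]-4-(hydroxymethyl)-2-[(triethylsilyl)oxy]pent-4-enoate | COC(=O)[C@@H](O[Si](CC)(CC)CC)C/C(CO)=C/[Si](C)(C)c1ccccc1 | intermediate
12 | methyl (2S,4Z)-4-(hydroxymethyl)-5-iodo-2-[(triethylsilyl)oxy]pent-4-enoate | COC(=O)[C@@H](O[Si](CC)(CC)CC)C/C(CO)=C/I | intermediate
13 | methyl (2S,4Z,8S,9Z)-8-hydroxy-4-(hydroxymethyl)-8-methyl-10-(tributylstannyl)-2-[(triethylsilyl)oxy]deca-4,9-dien-6-ynoate | COC(=O)[C@@H](O[Si](CC)(CC)CC)C/C(CO)=C/C#C[C@@](C)(O)/C=C\[Sn](CCCC)(CCCC)CCCC | intermediate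
14 | methyl (2S)-3-[(2S,3R)-2-(hydroxymethyl)-3-[(3S,4Z)-3-hydroxy-3-methyl-5-(tributylstannyl)pent-4-en-1-yn-1-yl]oxiran-2-yl]-2-[(triethylsilyl)oxy]propanoate | COC(=O)[C@@H](O[Si](CC)(CC)CC)C[C@@]1(CO)O[C@@H]1C#C[C@@](C)(O)/C=C\[Sn](CCCC)(CCCC)CCCC | intermediate
15 | 14 with the primary (C14) hydroxyl as tert-butyldimethylsilyl ether | COC(=O)[C@@H](O[Si](CC)(CC)CC)C[C@@]1(CO[Si](C)(C)C(C)(C)C)O[C@@H]1C#C[C@@](C)(O)/C=C\[Sn](CCCC)(CCCC)CCCC | intermediate
16 | C7 aldehyde corresponding to ester 15 (C8 OSiEt3; C1–C10 epoxide; C2≡C3; C4 carbinol; (Z)-C5=C6–SnBu3) | O=C[C@@H](O[Si](CC)(CC)CC)C[C@@]1(CO[Si](C)(C)C(C)(C)C)O[C@@H]1C#C[C@@](C)(O)/C=C\[Sn](CCCC)(CCCC)CCCC | intermediate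
17 | methyl 3-hydroxypropanoate | COC(=O)CCO | starting material
18 | methyl 3-[(triethylsilyl)oxy]propanoate | COC(=O)CCO[Si](CC)(CC)CC | intermediate
19 | aldol adduct: C7 carbinol, C11 bearing CO2Me (C12) and CH2OSiEt3 (C13); mixture at C7 and C11; other centres as in 16 | COC(=O)C(CO[Si](CC)(CC)CC)C(O)[C@@H](O[Si](CC)(CC)CC)C[C@@]1(CO[Si](C)(C)C(C)(C)C)O[C@@H]1C#C[C@@](C)(O)/C=C\[Sn](CCCC)(CCCC)CCCC | intermediate
20 | β-keto ester: C7 ketone of 19; mixture at C11 | COC(=O)C(CO[Si](CC)(CC)CC)C(=O)[C@@H](O[Si](CC)(CC)CC)C[C@@]1(CO[Si](C)(C)C(C)(C)C)O[C@@H]1C#C[C@@](C)(O)/C=C\[Sn](CCCC)(CCCC)CCCC | intermediate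
21 | (Z)-enol triflate: C7(OTf)=C11(CH2OSiEt3)CO2Me, OTf cis to CO2Me; C2≡C3 alkyne | COC(=O)/C(CO[Si](CC)(CC)CC)=C(\OS(=O)(=O)C(F)(F)F)[C@@H](O[Si](CC)(CC)CC)C[C@@]1(CO[Si](C)(C)C(C)(C)C)O[C@@H]1C#C[C@@](C)(O)/C=C\[Sn](CCCC)(CCCC)CCCC | intermediate
22 | as 21 with a cis C2=C3 alkene in place of the alkyne | COC(=O)/C(CO[Si](CC)(CC)CC)=C(\OS(=O)(=O)C(F)(F)F)[C@@H](O[Si](CC)(CC)CC)C[C@@]1(CO[Si](C)(C)C(C)(C)C)O[C@@H]1/C=C\[C@@](C)(O)/C=C\[Sn](CCCC)(CCCC)CCCC | intermediate
23 | ten-membered (2E,4Z)-dienoate methyl ester: ring C1–C10, C1–C10 epoxide, cis C2=C3, C4 carbinol, cis C5=C6, exocyclic C7=C11 with CO2Me cis to C6; C8 and C13 OSiEt3; C14 OSiMe2tBu | CC[Si](CC)(CC)O[C@H]1C[C@@]2(CO[Si](C)(C)C(C)(C)C)O[C@@H]2/C=C\[C@@](C)(O)/C=C\C1=C(\CO[Si](CC)(CC)CC)C(=O)OC | intermediate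
24 | carboxylic acid of 23 (key-step precursor) | CC[Si](CC)(CC)O[C@H]1C[C@@]2(CO[Si](C)(C)C(C)(C)C)O[C@@H]2/C=C\[C@@](C)(O)/C=C\C1=C(\CO[Si](CC)(CC)CC)C(=O)O | intermediate
25 | iodolactone: butenolide closed on C6, iodine on C5 anti to the lactone oxygen, C4 OH free (key-step product) | CC[Si](CC)(CC)O[C@H]1C[C@@]2(CO[Si](C)(C)C(C)(C)C)O[C@@H]2/C=C\[C@@](C)(O)[C@H](I)[C@H]2OC(=O)C(CO[Si](CC)(CC)CC)=C12 | intermediate
26 | bis-epoxy butenolide with cis C4–C5 epoxide; C8 and C13 OSiEt3; C14 OSiMe2tBu | CC[Si](CC)(CC)O[C@H]1C[C@@]2(CO[Si](C)(C)C(C)(C)C)O[C@@H]2/C=C\[C@@]2(C)O[C@H]2[C@H]2OC(=O)C(CO[Si](CC)(CC)CC)=C12 | intermediate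
27 | C8,C13-diol of 26 (C14 OSiMe2tBu) | O[C@H]1C[C@@]2(CO[Si](C)(C)C(C)(C)C)O[C@@H]2/C=C\[C@@]2(C)O[C@H]2[C@H]2OC(=O)C(CO)=C12 | intermediate
28 | C13 acetate of 27 (C8 OH free) | O[C@H]1C[C@@]2(CO[Si](C)(C)C(C)(C)C)O[C@@H]2/C=C\[C@@]2(C)O[C@H]2[C@H]2OC(=O)C(COC(C)=O)=C12 | intermediate
29 | C8 methacrylate of 28 (C14 OSiMe2tBu) | C=C(C)C(=O)O[C@H]1C[C@@]2(CO[Si](C)(C)C(C)(C)C)O[C@@H]2/C=C\[C@@]2(C)O[C@H]2[C@H]2OC(=O)C(COC(C)=O)=C12 | intermediate
30 | target: 13-acetoxy-1,10:4,5-diepoxy-14-hydroxy-8-methacryloyloxy butenolide (CNP0207684.1) | C=C(C)C(=O)O[C@H]1C[C@@]2(CO)O[C@@H]2/C=C\[C@@]2(C)O[C@H]2[C@H]2OC(=O)C(COC(C)=O)=C12 | target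

**Step count and risks**

Total step count: 27. Longest linear sequence: 21 steps (steps 6–14 and 16–27 from methyl (S)-glycidate; equally steps 1–5, 11–14 and 16–27 from the enynol).

Steps most likely to fail:

1. Step 20 (Stille ring closure). Tin-to-palladium transfer at the crowded, tetrasubstituted alkenylpalladium triflate may be slow, so that oligomerisation, protodestannylation and ionisation of the vinyl epoxide by zerovalent palladium take over. The fallback moves the palladium chemistry ahead of the vinyl epoxide and closes the ring without palladium. It sets out from enol triflate 21. Pd(PPh3)4-catalysed exchange of the triflate for tin with Me3Sn–SnMe3 and LiCl (THF, 60 °C) would give the bis-stannane alkyne F1. Semi-hydrogenation as in step 19 would give the cis-alkene bis-stannane F2. One equivalent of I2 (CH2Cl2, −78 °C) should cleave the electron-rich tributylstannyl alkene in preference to the ester-deactivated, tetrasubstituted trimethylstannyl alkene and give the (Z)-alkenyl iodide F3. Copper-mediated intramolecular stannane–iodide coupling with Cu(O2C–C4H3S) (copper thiophene-2-carboxylate) in NMP at 0 °C, helped by the ester cis to tin, would close C6–C7 and return to 23.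

2. Step 22 (key iodolactonization). Iodonium formation may show poor facial selectivity if the ring does not hold the hydroxyl-eclipsed arrangement, and iodine may then also add syn to the C4 methyl group. The fallback replaces control by the free hydroxyl with steric control by a silyl ether. It sets out from acid 24. N-(Trimethylsilyl)imidazole followed by aqueous work-up would give the C4 trimethylsilyl ether acid F4. In F4 the silyloxy group is the largest substituent on C4 and should stand anti to the incoming iodine. Iodolactonization under the conditions of step 22 would then give the silyl-protected iodolactone F5. K2CO3 in MeOH at 0 °C removes the trimethylsilyl group (the most labile silyl group present) and the alkoxide closes the epoxide, returning to 26.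

3. Step 19 (semi-hydrogenation). The alkyne is flanked by a quaternary carbinol and an epoxide carbon, so reduction may be slow, and long exposure to palladium and hydrogen invites loss of tin or over-reduction. The fallback changes from surface hydrogenation to electron-transfer reduction. From 21, zinc dust activated with Cu(OAc)2 and AgNO3 in MeOH/H2O reduces alkynes activated by a propargylic oxygen to cis alkenes without palladium or hydrogen gas, and would lead to 22 through no new compound (F0).

**Further compounds**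

F1 | step 20 | bis-stannane alkyne: 21 with SnMe3 in place of OTf on C7 (SnMe3 cis to CO2Me) | COC(=O)/C(CO[Si](CC)(CC)CC)=C(\[Sn](C)(C)C)[C@@H](O[Si](CC)(CC)CC)C[C@@]1(CO[Si](C)(C)C(C)(C)C)O[C@@H]1C#C[C@@](C)(O)/C=C\[Sn](CCCC)(CCCC)CCCC
F2 | step 20 | cis-alkene bis-stannane: F1 with a cis C2=C3 alkene | COC(=O)/C(CO[Si](CC)(CC)CC)=C(\[Sn](C)(C)C)[C@@H](O[Si](CC)(CC)CC)C[C@@]1(CO[Si](C)(C)C(C)(C)C)O[C@@H]1/C=C\[C@@](C)(O)/C=C\[Sn](CCCC)(CCCC)CCCC
F3 | step 20 | (Z)-alkenyl iodide: F2 with iodine in place of SnBu3 on C6 | COC(=O)/C(CO[Si](CC)(CC)CC)=C(\[Sn](C)(C)C)[C@@H](O[Si](CC)(CC)CC)C[C@@]1(CO[Si](C)(C)C(C)(C)C)O[C@@H]1/C=C\[C@@](C)(O)/C=C\I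
F4 | step 22 | C4 trimethylsilyl ether of acid 24 | CC[Si](CC)(CC)O[C@H]1C[C@@]2(CO[Si](C)(C)C(C)(C)C)O[C@@H]2/C=C\[C@@](C)(O[Si](C)(C)C)/C=C\C1=C(\CO[Si](CC)(CC)CC)C(=O)O
F5 | step 22 | C4 trimethylsilyl ether of iodolactone 25 | CC[Si](CC)(CC)O[C@H]1C[C@@]2(CO[Si](C)(C)C(C)(C)C)O[C@@H]2/C=C\[C@@](C)(O[Si](C)(C)C)[C@H](I)[C@H]2OC(=O)C(CO[Si](CC)(CC)CC)=C12
F0 | step 19 | none | none
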